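**Plan**

- Retrosynthesis first removes ring A as a whole. In ring A (the terminal 2,4-dihydroxy-6-methylbenzoyl ring, C1 bearing the carbonyl), C1 and C6 carry carbonyl and methyl like the two alkyne carbons of a but-2-ynoate, and C2–C5 carry oxygen at C2 and C4 like the carbon chain of an acetoacetate dienol ether. Cutting C1–C2 and C5–C6 therefore gives an aryl but-2-ynoate and 1-methoxy-1,3-bis(trimethylsilyloxy)buta-1,3-diene.
- The butynoate C–O bond and then the ring B/ring C depside C–O bond are cut next. This leads to but-2-ynoic acid, a 4-O-benzyl-2-O-methyl orsellinic acid (ring B) and methyl orsellinate (ring C); both arenes come from methyl orsellinate.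
- Forward: rings C and B are used as bought arenes and joined by esterification, the butynoate is attached, and ring A is the only ring built, by Diels–Alder benzannulation in the last step.
- Stereochemistry: the target has no stereocentre and no stereogenic double bond. The selectivity questions are regiochemical only (which phenol reacts, and the orientation of the cycloaddition).

Key step: step 9

Assumption: the chelated 2-hydroxyl of orsellinate esters (hydrogen-bonded to the ester carbonyl) is taken to stay unreactive towards one equivalent of an alkylating or acylating agent, so ring C needs no permanent protecting group.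

**Route**

Step 1
Reactants: 1 methyl orsellinate (methyl 2,4-dihydroxy-6-methylbenzoate)
Product: 2 methyl 4-(benzyloxy)-2-hydroxy-6-methylbenzoate
Conditions: BnBr (1.05 equiv), K2CO3, acetone, reflux
Reagents that add atoms: benzyl bromide, BrCc1ccccc1
Why: Williamson etherification should go only at O-4, because the 2-hydroxyl is hydrogen-bonded to the ester carbonyl and is less acidic and less nucleophilic than the para hydroxyl.

Step 2
Reactants: 2 methyl 4-(benzyloxy)-2-hydroxy-6-methylbenzoate
Product: 3 methyl 4-(benzyloxy)-2-methoxy-6-methylbenzoate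
Conditions: MeI (excess), K2CO3, DMF, 50 °C
Reagents that add atoms: iodomethane, CI
Why: Williamson methylation of the remaining chelated phenol is expected under these more forcing polar aprotic conditions, since no other acidic site is left.

Step 3
Reactants: 3 methyl 4-(benzyloxy)-2-methoxy-6-methylbenzoate
Product: 4 4-(benzyloxy)-2-methoxy-6-methylbenzoic acid
Conditions: KOH, DMSO/H2O, 90 °C; then 1 M HCl
Reagents that add atoms: potassium hydroxide, [K+].[OH-]
Why: Saponification of the di-ortho-substituted methyl benzoate needs poorly solvated hydroxide in hot aqueous DMSO, the usual conditions for hindered orsellinate esters, and both ethers are inert to base.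

Step 4
Reactants: 4 4-(benzyloxy)-2-methoxy-6-methylbenzoic acid; 1 methyl orsellinate
Product: 5 methyl 4-{[4-(benzyloxy)-2-methoxy-6-methylbenzoyl]oxy}-2-hydroxy-6-methylbenzoate
Conditions: (CF3CO)2O, toluene, rt
Reagents that add atoms: none
Why: In this trifluoroacetic anhydride-mediated esterification the mixed anhydride of the electron-rich, di-ortho-substituted acid should ionise towards an aroyl cation that acylates the free para hydroxyl of 1, while the chelated 2-hydroxyl stays out, as is usual in depside couplings.

Step 5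
Reactants: 5 methyl 4-{[4-(benzyloxy)-2-methoxy-6-methylbenzoyl]oxy}-2-hydroxy-6-methylbenzoate
Product: 6 methyl 2-hydroxy-4-[(4-hydroxy-2-methoxy-6-methylbenzoyl)oxy]-6-methylbenzoate
Conditions: H2 (1 atm), 10% Pd/C, EtOAc, rt
Reagents that add atoms: none
Why: Catalytic hydrogenolysis of the benzyl aryl ether should free the ring B phenol without touching the aryl ester, the methyl ester or the methyl ether.

Step 6
Reactants: 6 methyl 2-hydroxy-4-[(4-hydroxy-2-methoxy-6-methylbenzoyl)oxy]-6-methylbenzoate; 7 but-2-ynoic acid
Product: 8 methyl 4-{[4-(but-2-ynoyloxy)-2-methoxy-6-methylbenzoyl]oxy}-2-hydroxy-6-methylbenzoate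
Conditions: DCC (1.1 equiv), DMAP (10 mol%), CH2Cl2, 0 °C
Reagents that add atoms: none
Why: Steglich esterification of the unhindered linear acid should acylate the only non-chelated phenol (ring B O-4) at 0 °C, where acyl transfer outruns addition of DMAP to the triple bond and the hindered depside carbonyl and the chelated ring C hydroxyl are left alone.

Step 7
Reactants: 9 methyl acetoacetate
Product: 10 methyl 3-(trimethylsilyloxy)but-2-enoate (E/Z mixture)
Conditions: Me3SiCl, Et3N, hexane, rt
Reagents that add atoms: chlorotrimethylsilane, C[Si](C)(C)Cl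
Why: O-Silylation of the enol of the β-keto ester (silyl enol ether formation) is a standard transformation, and the amine hydrochloride is removed by filtration.

Step 8
Reactants: 10 methyl 3-(trimethylsilyloxy)but-2-enoate
Product: 11 1-methoxy-1,3-bis(trimethylsilyloxy)buta-1,3-diene (E/Z mixture at the ketene acetal)
Conditions: LiN(iPr)2, THF, −78 °C; then Me3SiCl, −78 °C to rt; distilled and used fresh
Reagents that add atoms: chlorotrimethylsilane, C[Si](C)(C)Cl
Why: Vinylogous (γ) deprotonation gives the extended ester dienolate, which is trapped on oxygen as the silyl ketene acetal, the standard preparation of this diene.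

Step 9
Reactants: 8 methyl 4-{[4-(but-2-ynoyloxy)-2-methoxy-6-methylbenzoyl]oxy}-2-hydroxy-6-methylbenzoate; 11 1-methoxy-1,3-bis(trimethylsilyloxy)buta-1,3-diene
Product: 15 methyl 4-({4-[(2,4-dihydroxy-6-methylbenzoyl)oxy]-2-methoxy-6-methylbenzoyl}oxy)-2-hydroxy-6-methylbenzoate (target CNP0563156.0), via ring C trimethylsilyl ether 12 (not isolated), via cyclohexa-1,4-diene cycloadduct 13 (not isolated), via tris(trimethylsilyl) ether 14 (not isolated)
Conditions: MeC(OSiMe3)=NSiMe3 (BSA, 1.3 equiv), toluene, 60 °C; then 11 (3 equiv), 120 °C, sealed tube; then 1 M HCl, THF, rt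
Reagents that add atoms: none
Why: The chelated ring C phenol, which would otherwise protonate the silyl ketene acetal, is first capped in the flask as trimethylsilyl ether 12; diene 11 then adds to the but-2-ynoate in a thermal, strongly asynchronous (4+2) cycloaddition in which the unsubstituted CH2 terminus (largest HOMO coefficient) bonds to the methyl-bearing β-carbon and the ketene acetal carbon bonds to the α-carbon, so that C5–C6 and C1–C2 of ring A form and the six-membered ring closes in one intermolecular Diels–Alder event to give 13. The closest known reaction type is the Diels–Alder benzannulation of 1,1,3-trioxygenated butadienes (1,1-dialkoxy-3-silyloxy and 1-alkoxy-1,3-bis(silyloxy) dienes) with 2-alkynoates, which gives resorcylate esters. The mixed silyl methyl ketal of 13 should then lose methanol by 1,4-elimination, its silylated oxygen staying on carbon to become the C2 hydroxyl, to give arene 14, and dilute acid removes the three silyl groups. The ketal carbon of 13 is the only stereocentre formed; it is racemic and vanishes on aromatisation, so no stereocontrol is involved. The step needs regioselectivity, secured by the matched polarisation of the diene (nucleophilic CH2 terminus) and the ynoate (electrophilic β-carbon), which places CH3 at C6 and OH at C2 and C4; it also needs dienophile reactivity, which the electron-poor aryl ester supplies by lowering the LUMO of the β-methyl ynoate, while the di-ortho-substituted depside carbonyl and the methyl ester are too hindered for the neutral diene to attack.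

**Compound list**

1 | methyl orsellinate (methyl 2,4-dihydroxy-6-methylbenzoate) | COC(=O)c1c(C)cc(O)cc1O | starting material
2 | methyl 4-(benzyloxy)-2-hydroxy-6-methylbenzoate | COC(=O)c1c(C)cc(OCc2ccccc2)cc1O | intermediate
3 | methyl 4-(benzyloxy)-2-methoxy-6-methylbenzoate | COC(=O)c1c(C)cc(OCc2ccccc2)cc1OC | intermediate
4 | 4-(benzyloxy)-2-methoxy-6-methylbenzoic acid | OC(=O)c1c(C)cc(OCc2ccccc2)cc1OC | intermediate
5 | methyl 4-{[4-(benzyloxy)-2-methoxy-6-methylbenzoyl]oxy}-2-hydroxy-6-methylbenzoate | COC(=O)c1c(C)cc(OC(=O)c2c(C)cc(OCc3ccccc3)cc2OC)cc1O | intermediate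
6 | methyl 2-hydroxy-4-[(4-hydroxy-2-methoxy-6-methylbenzoyl)oxy]-6-methylbenzoate (didepside phenol) | COC(=O)c1c(C)cc(OC(=O)c2c(C)cc(O)cc2OC)cc1O | intermediate
7 | but-2-ynoic acid | CC#CC(=O)O | starting material
8 | methyl 4-{[4-(but-2-ynoyloxy)-2-methoxy-6-methylbenzoyl]oxy}-2-hydroxy-6-methylbenzoate (didepside but-2-ynoate) | CC#CC(=O)Oc1cc(C)c(C(=O)Oc2cc(C)c(C(=O)OC)c(O)c2)c(OC)c1 | intermediate
9 | methyl acetoacetate | CC(=O)CC(=O)OC | starting material
10 | methyl 3-(trimethylsilyloxy)but-2-enoate (E/Z mixture) | COC(=O)C=C(C)O[Si](C)(C)C | intermediate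
11 | 1-methoxy-1,3-bis(trimethylsilyloxy)buta-1,3-diene (E/Z mixture) | C=C(O[Si](C)(C)C)C=C(OC)O[Si](C)(C)C | intermediate
12 | methyl 4-{[4-(but-2-ynoyloxy)-2-methoxy-6-methylbenzoyl]oxy}-6-methyl-2-(trimethylsilyloxy)benzoate (ring C trimethylsilyl ether of 8) | CC#CC(=O)Oc1cc(C)c(C(=O)Oc2cc(C)c(C(=O)OC)c(O[Si](C)(C)C)c2)c(OC)c1 | intermediate (not isolated)
13 | aryl 6-methoxy-2-methyl-4,6-bis(trimethylsilyloxy)cyclohexa-1,4-diene-1-carboxylate, aryl being the ring B/ring C unit of 12 (racemic at the ketal carbon) | CC1=C(C(=O)Oc2cc(C)c(C(=O)Oc3cc(C)c(C(=O)OC)c(O[Si](C)(C)C)c3)c(OC)c2)C(OC)(O[Si](C)(C)C)C=C(O[Si](C)(C)C)C1 | intermediate (not isolated)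
14 | tris(trimethylsilyl) ether of 15 (ring A O-2 and O-4, ring C O-2 silylated) | COC(=O)c1c(C)cc(OC(=O)c2c(C)cc(OC(=O)c3c(C)cc(O[Si](C)(C)C)cc3O[Si](C)(C)C)cc2OC)cc1O[Si](C)(C)C | intermediate (not isolated)
15 | methyl 4-({4-[(2,4-dihydroxy-6-methylbenzoyl)oxy]-2-methoxy-6-methylbenzoyl}oxy)-2-hydroxy-6-methylbenzoate (CNP0563156.0) | COC(=O)c1c(C)cc(OC(=O)c2c(C)cc(OC(=O)c3c(C)cc(O)cc3O)cc2OC)cc1O | target

**Step count**

Total steps: 9. Longest linear sequence: 7 (steps 1, 2, 3, 4, 5, 6, 9 from methyl orsellinate); the diene branch (steps 7 and 8) joins at step 9.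

**Steps most likely to fail**

1. Step 9. The cycloaddition to the β-methyl ynoate may be slower than thermal decomposition or adventitious hydrolysis of the diene. The diene may also attack an ester carbonyl, or the ketal may ionise with loss of silanol instead of methanol and leave a methyl ether at C2 of ring A. Fallback: ring A is brought in ready-made and joined by a third depside esterification. Setting out from 1 and 6, compound 1 is dibenzylated (BnBr excess, K2CO3, DMF, 70 °C) to methyl 2,4-bis(benzyloxy)-6-methylbenzoate F1. This is saponified (KOH, DMSO/H2O, 90 °C) to 2,4-bis(benzyloxy)-6-methylbenzoic acid F2. The acid is condensed with didepside phenol 6 ((CF3CO)2O, toluene, rt) to methyl 4-[(4-{[2,4-bis(benzyloxy)-6-methylbenzoyl]oxy}-2-methoxy-6-methylbenzoyl)oxy]-2-hydroxy-6-methylbenzoate F3. Hydrogenolysis (H2, 10% Pd/C, EtOAc) then comes back to the route at 15.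

2. Step 6. With two phenols and an aryl ester in the substrate, acyl transfer may reach the ring C hydroxyl or scramble the depside link. The O-acylisourea may also rearrange to the N-acylurea, or the nucleophilic catalyst may add to the activated triple bond, giving mixtures that are hard to separate at this late stage. Fallback: the butynoate is put on ring B before the depside bond is made. Setting out from 4, the acid is converted (Me2NCH(OtBu)2, toluene, 80 °C) into tert-butyl 4-(benzyloxy)-2-methoxy-6-methylbenzoate F4. Hydrogenolysis (H2, 10% Pd/C, EtOAc) gives tert-butyl 4-hydroxy-2-methoxy-6-methylbenzoate F5. This monophenol, free of a second hydroxyl and of any aryl ester, is acylated with excess 7 (DCC, DMAP, CH2Cl2, 0 °C) to tert-butyl 4-(but-2-ynoyloxy)-2-methoxy-6-methylbenzoate F6. The tert-butyl ester is cleaved (CF3CO2H, anisole, CH2Cl2, rt) to 4-(but-2-ynoyloxy)-2-methoxy-6-methylbenzoic acid F7. Condensation with 1 ((CF3CO)2O, toluene, rt) comes back to the route at 8.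

3. Step 4. The mixed anhydride may acylate ring C at O-2 or at a ring carbon as well as at O-4, or transfer the trifluoroacetyl group, and the hindered acid may be captured only slowly. Fallback: O-2 of ring C is masked so that a single nucleophilic site remains. Setting out from 1 and 4, compound 1 is allylated at O-4 (allyl bromide, K2CO3, acetone, reflux) to methyl 4-(allyloxy)-2-hydroxy-6-methylbenzoate F8. Benzylation (BnBr, K2CO3, DMF, 60 °C) gives methyl 4-(allyloxy)-2-(benzyloxy)-6-methylbenzoate F9. Deallylation (Pd(PPh3)4, morpholine, THF, rt) gives methyl 2-(benzyloxy)-4-hydroxy-6-methylbenzoate F10. Condensation with 4 ((CF3CO)2O in excess, toluene, rt) gives methyl 2-(benzyloxy)-4-{[4-(benzyloxy)-2-methoxy-6-methylbenzoyl]oxy}-6-methylbenzoate F11. Hydrogenolysis of both benzyl ethers (H2, 10% Pd/C, EtOAc) comes back to the route at 6.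

**Further compounds**

F1 | step 9 | methyl 2,4-bis(benzyloxy)-6-methylbenzoate | COC(=O)c1c(C)cc(OCc2ccccc2)cc1OCc1ccccc1
F2 | step 9 | 2,4-bis(benzyloxy)-6-methylbenzoic acid | OC(=O)c1c(C)cc(OCc2ccccc2)cc1OCc1ccccc1
F3 | step 9 | methyl 4-[(4-{[2,4-bis(benzyloxy)-6-methylbenzoyl]oxy}-2-methoxy-6-methylbenzoyl)oxy]-2-hydroxy-6-methylbenzoate | COC(=O)c1c(C)cc(OC(=O)c2c(C)cc(OC(=O)c3c(C)cc(OCc4ccccc4)cc3OCc3ccccc3)cc2OC)cc1O
F4 | step 6 | tert-butyl 4-(benzyloxy)-2-methoxy-6-methylbenzoate | CC(C)(C)OC(=O)c1c(C)cc(OCc2ccccc2)cc1OC
F5 | step 6 | tert-butyl 4-hydroxy-2-methoxy-6-methylbenzoate | CC(C)(C)OC(=O)c1c(C)cc(O)cc1OC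
F6 | step 6 | tert-butyl 4-(but-2-ynoyloxy)-2-methoxy-6-methylbenzoate | CC#CC(=O)Oc1cc(C)c(C(=O)OC(C)(C)C)c(OC)c1
F7 | step 6 | 4-(but-2-ynoyloxy)-2-methoxy-6-methylbenzoic acid | CC#CC(=O)Oc1cc(C)c(C(=O)O)c(OC)c1
F8 | step 4 | methyl 4-(allyloxy)-2-hydroxy-6-methylbenzoate | COC(=O)c1c(C)cc(OCC=C)cc1O
F9 | step 4 | methyl 4-(allyloxy)-2-(benzyloxy)-6-methylbenzoate | COC(=O)c1c(C)cc(OCC=C)cc1OCc1ccccc1
F10 | step 4 | methyl 2-(benzyloxy)-4-hydroxy-6-methylbenzoate | COC(=O)c1c(C)cc(O)cc1OCc1ccccc1
F11 | step 4 | methyl 2-(benzyloxy)-4-{[4-(benzyloxy)-2-methoxy-6-methylbenzoyl]oxy}-6-methylbenzoate | COC(=O)c1c(C)cc(OC(=O)c2c(C)cc(OCc3ccccc3)cc2OC)cc1OCc1ccccc1
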